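Start with the catalyst. In each run, catalyst joins starting material and coupling partner into target, and every reading is of target, so each is told here as a share of the starting material charged.

| flask | starting material | coupling partner | catalyst | time |
|---|---|---|---|---|
| teal | 120 mM | 144 mM | 3.60 mM |  |
| blue | 60.0 mM | 84.0 mM | 3.60 mM |  |
| amber | 120 mM | 144 mM | 7.20 mM |  |
| green | 60.0 mM | 144 mM | 1.80 mM | 30 min |

| run | time / min | [target] / mM |
|---|---|---|
| teal run | 4.3 | 7.5 |
| teal run | 8.6 | 15.5 |
| teal run | 13 | 26.4 |
| teal run | 17 | 35.7 |
| teal run | 21 | 45.7 |
| teal run | 26 | 56.6 |
| teal run | 30 | 64.8 |
| blue run | 4.3 | 3.5 |
| blue run | 8.6 | 6.7 |
| blue run | 13 | 10.3 |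
| blue run | 17 | 13.3 |
| blue run | 21 | 16.4 |
| blue run | 26 | 20.8 |
| blue run | 30 | 22.7 |
| amber run | 4.3 | 10.6 |
| amber run | 8.6 | 22.0 |
| amber run | 13 | 34.8 |
| amber run | 17 | 46.3 |
| amber run | 21 | 56.9 |
| amber run | 26 | 68.9 |
| amber run | 30 | 76.1 |

(standard deviation of a reading: 0.4 mM)

1. reaction order in [catalyst] at the outset, round the charge of the teal run, defined at two percent of the starting material turned into target
2. the blue run starts with 60.0 mM less of starting material and of coupling partner than the teal run, and with no target. Compared where both hold the same amount of starting material, once fifteen percent of what the blue run was charged with has turned into target, is the blue run faster, slower or alike (within a tenth)?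
3. target in the green run at 30 min, as a share of the starting material charged

- Overall: starting material + coupling partner -> target, with catalyst as catalyst.
- Constant volume, constant temperature.
- Bound and free are read together.
- "The second partner" is coupling partner.
- An order is taken over about fifteen percent of the charge, up and down.

**One number.** The amber and teal runs differ in one thing: amber holds twice the catalyst. At the second reading, amber has turned 18.3% of its charge and teal 12.9%. The ratio of these shares, 1.42, is the catalyst return: the factor, as read here, that doubling the catalyst gives the target made by that reading. A return of 2 means added catalyst works in full, and 1 means it does nothing. The order in catalyst, read this way, is its logarithm to base 2, here 0.505.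

**Reading it.** The green run holds half the catalyst of the blue run, so this estimate divides the blue run's 37.8% at the last reading by the return, which gives 26.7% for the green run. Green also carries 2.40 of partner per unit of starting material against blue's 1.40, and this reckoning makes no allowance for that.

**Its test.** By the last reading, the amber-to-teal ratio has fallen to 1.17, less than the return. In these two runs, one number therefore describes the early readings, not the whole run.

**The forecast.** It gives an order of 0.5 and a green share of 33%, above the share reckoned here. On the blue run it says “Blue is therefore slower, because it holds less target.”

**The flask.** The order is 0.51, the green run reaches 34.7%, and the blue run is slower, at 0.46 of the teal rate where both hold the same amount of starting material.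

    catalyst + starting material → catalyst-substrate complex (26.10 /M/min)
    catalyst-substrate complex + coupling partner → target + catalyst (30.36 /M/min)
    starting material + coupling partner + target → 2 target (4.146 /M²/min)
    2 catalyst ⇌ resting dimer, settled at all times (5650 /M)

**The dimer.** The return, taken from readings, names no resting dimer, the catalyst's resting state, yet its size reflects one. Applied to the amber run, it shortens teal's 14.6 min to a quarter of the charge into 10.3 min, and amber took 11.2 min. Applied to the green run, it gave 26.7% against 34.7%. With the resting dimer taken away, the order rises from 0.51 to 0.90, and the green run reaches 77.6% instead of 34.7%.

(Readings and results stem from a simulated flask on assumed constants.)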